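## Analysis of the target

The target is a diphenyl ether with no stereocentre. Ring A (C1–C6) and ring B (C1'–C6') are joined by one oxygen between C6 and C1', and each ring carries a hydroxyl ortho to that oxygen (C1–OH and C2'–OH). Five bromines complete the substitution, at C2 and C4 of ring A and at C3', C5' and C6' of ring B, leaving hydrogen only at C3, C5 and C4'. The sensitive elements are the two electron-rich bromophenol rings, which are easily oxidized or over-halogenated, and the five C–Br bonds, which rule out low-valent transition metals, hydrogenolysis and aryllithium chemistry once they are in place. The main difficulty is the ether bond: C1' is flanked by C2'–O and C6'–Br, C6 by C1–O, neither ring has an activating group for nucleophilic aromatic substitution, and a metal-catalysed etherification would have to ignore the bromides. The two rings also follow different logic. Ring B has a bromine at C6' that is meta to its hydroxyl and a hydrogen at C4', a pattern that direct bromination of a catechol ether does not give. Ring A has bromine at exactly the two carbons ortho and para to C1–OH that are not occupied by the ether oxygen, which is the pattern left when a cyclohexenone is oxidized to a phenol by bromine. The plan rests on this: C1 is treated as a former carbonyl carbon and C6 as the former aryloxy-bearing vinyl carbon of a 2-aryloxycyclohex-2-enone.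

## Retrosynthetic reasoning

**Target 13 to methyl ether 12.** The O–CH3 bond on the C2' oxygen is cut first. 3,4,6-Tribromo-2-(3,5-dibromo-2-hydroxyphenoxy)phenol (13) is traced to its 2'-O-methyl ether, 2,4-dibromo-6-(2,3,5-tribromo-6-methoxyphenoxy)phenol (12). The methyl group keeps the two oxygens of ring B distinct, so that only one of them can ever act as a nucleophile, and it is inert to bromination in acid. The forward reaction only has to cleave an aryl methyl ether without touching the diaryl ether or the C–Br bonds.

**Methyl ether 12 to enone 9 (the central disconnection).** The C2–Br and C4–Br bonds are removed together with the aromaticity of ring A, which leads to 2-(2,3,5-tribromo-6-methoxyphenoxy)cyclohex-2-en-1-one (9). The cut is made here because both bromines sit where a newly formed C1 hydroxyl directs them and because C6 is blocked by the ether oxygen, so no regiochemical choice remains. The gain is that the hindered diaryl ether bond no longer has to be made between two aromatic carbons. It becomes an ordinary substitution on an alicycle, made without a metal and before ring A exists. The forward reaction has to oxidize the enone to the phenol and deliver two bromines, and it must leave ring B and the enol-ether double bond alone.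

**Enone 9 to phenol 5 and epoxy ketone 7.** The bond between the ether oxygen and the enone α-carbon is cut. This gives 2,3,5-tribromo-6-methoxyphenol (5) and 7-oxabicyclo[4.1.0]heptan-2-one (7). An α,β-epoxy ketone is attacked by oxygen nucleophiles at the carbonyl-activated α-carbon, and the resulting β-hydroxy ketone dehydrates to the 2-substituted enone, so the alkene ends up exactly where the later aromatization needs it. The forward reaction has to make a weakly nucleophilic, doubly ortho-substituted phenoxide open the epoxide.

**Epoxy ketone 7 to cyclohexenone 6.** The epoxide C–O bonds are removed, giving cyclohex-2-en-1-one (6). Nucleophilic epoxidation of an enone is one of the most dependable ways to oxidize its α-carbon.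

**Phenol 5 to aldehyde 3.** The C–O bond of the phenolic hydroxyl is traced to a C–CHO bond, through 2,3,5-tribromo-6-methoxyphenyl formate (4) to 3,5,6-tribromo-2-methoxybenzaldehyde (3). This is why the two ring B oxygens are distinct from the outset: one enters as a phenol oxygen and is methylated, the other enters as a formyl carbon and is revealed by peracid oxidation. The forward reaction needs the aryl group, not the hydride, to migrate.

**Aldehyde 3 to salicylaldehydes 2 and 1.** The O–CH3 bond is cut to give 3,5,6-tribromo-2-hydroxybenzaldehyde (2). The C3–Br and C5–Br bonds of 2 are then cut to give 2-bromo-6-hydroxybenzaldehyde (1). In 1 the hydroxyl, the formyl group and the resident bromine all direct an electrophile to the same two carbons, so the ring B pattern is fixed by one unambiguous dibromination. The awkward bromine, the future C6'–Br meta to the hydroxyl, and the formyl group are both bought in. Formylating a preformed tribrominated phenol at a deactivated carbon next to bromine is thereby avoided.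

## Alternatives that were turned down

**Alternative 1:** Ring B is disconnected between the ether carbon C1' and a flanking carbon, back to the acyclic keto ester A1 (methyl 6-(2-methoxyphenoxy)-5-oxohexanoate).
- Forward key step: an alkoxide base closes A1 by intramolecular Claisen condensation of the aryloxy-bearing methylene carbon onto the ester. This gives the symmetric dione A2 (2-(2-methoxyphenoxy)cyclohexane-1,3-dione). One carbonyl would then be converted into the vinylogous acyl bromide A3 (3-bromo-2-(2-methoxyphenoxy)cyclohex-2-en-1-one), which places C6'–Br. Brominative aromatization would supply C2'–OH with bromine at C3' and C5', and ring A would be brominated and demethylated at the end.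
- For it: the ether bond is made from an unhindered phenoxide at a primary α-halo ketone, which is a stronger C–O bond formation than the hindered epoxide opening chosen here. The symmetry of A2 removes any regiochemical question in the ring closure, and C6'–Br is placed by functional-group logic.
- Against it: ring A enters as an electron-rich anisole ring and would be brominated before or during the aromatization of ring B, with the ether oxygen competing with the methoxy group as director, so four bromines on two rings must be controlled late. The sequence is also longer (haloketo ester, etherification, Claisen closure, vinylogous bromide, aromatization, ring A bromination, demethylation).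
- Comparison: the chosen route carries ring B fully brominated from a simple aromatic starting material and has only two bromines left to place, both on a ring that has one activating group and one blocked position.

**Alternative 2:** The O–C1' and C6'–Br bonds of ring B are both traced to a 3-borylbenzyne.
- Forward key step: halogen–magnesium exchange on the iodo triflate A4 (2-iodo-3-(4,4,5,5-tetramethyl-1,3,2-dioxaborolan-2-yl)phenyl trifluoromethanesulfonate) releases the aryne. The magnesium aryloxide of A5 (2-methoxyphenol) adds at C1', and the arylmagnesium at C6' is quenched by an electrophilic bromine donor to give the boronate A6 (2-[3-bromo-2-(2-methoxyphenoxy)phenyl]-4,4,5,5-tetramethyl-1,3,2-dioxaborolane). Oxidation of C–B to C2'–OH, fourfold bromination and demethylation would follow.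
- For it: it is convergent, it sets three contiguous ring B substituents in one operation, and it places C6'–Br with positional certainty and without electrophilic substitution. On these points it is stronger than the chosen route.
- Against it: a magnesium aryloxide is a weak nucleophile for an aryne generated under Grignard conditions and competes with the organomagnesium reagent and with halide. The regiochemistry depends entirely on the directing effect of the boryl group. A4 needs its own multistep preparation. Four bromines must still be introduced late on two rings of different reactivity.
- Comparison: the chosen route has no organometallic step and no aryne regiochemistry to rely on; its uncertainty sits in one bromination whose possible pathways converge on the same phenol.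

**Alternative 3:** Both hydroxyls, C1–OH and C2'–OH, are traced to formyl groups. The diaryl ether of the dialdehyde A7 (3-bromo-2-(2-formylphenoxy)benzaldehyde) comes from fluoride displacement on a formyl-activated aryl fluoride by a formyl-bearing phenoxide.
- Forward key step: a peroxy acid converts both formyl groups of A7 into formates, and methanolysis in the same pot gives the bisphenol A8 (3-bromo-2-(2-hydroxyphenoxy)phenol). Bromination ortho and para to the two hydroxyls would then give the target directly.
- For it: it needs three or four steps, no protecting group and no metal, and the formyl groups serve twice, as activators and as latent hydroxyls. In step economy it is clearly stronger than the chosen route.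
- Against it: each formyl group has only an aryloxy donor ortho to it, and the one on ring B also has a bromine on its ring, so hydride migration to the carboxylic acid competes at two sites that must both go right in one pot. The last step must deliver exactly four bromines to two rings (C2, C4, C3', C5') with the ether oxygen directing toward C4' and C3/C5. Under- and over-brominated congeners of such ethers are very hard to separate, and an electron-rich bisphenol is exposed to oxidation by bromine.
- Comparison: the chosen route is longer. In exchange the ring B bromines are fixed at a stage where all directors agree and the product is a simple crystalline aldehyde, and the two rings never compete for bromine because ring B is already exhausted when ring A is formed.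

Key step: step 6

Assumption: epoxy ketone 7 and hydroxy ketone 8 are racemic; this has no consequence because their stereocentres are destroyed on the way to the achiral target.

## Route

**Step 1**
Reactants: 1 2-bromo-6-hydroxybenzaldehyde
Product: 2 3,5,6-tribromo-2-hydroxybenzaldehyde
Conditions: Br2 (2.2 equiv), AcOH, 20 → 50 °C
Reagents that add atoms: bromine, BrBr
Why: Electrophilic aromatic bromination; the hydroxyl directs to its free ortho and para carbons, which are also the carbons meta to the formyl group and ortho/para to the resident bromine, so only one dibromide is expected.

**Step 2**
Reactants: 2 3,5,6-tribromo-2-hydroxybenzaldehyde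
Product: 3 3,5,6-tribromo-2-methoxybenzaldehyde
Conditions: MeI, K2CO3, DMF, 40 °C
Reagents that add atoms: iodomethane, CI
Why: Williamson O-methylation of an acidic, non-enolizable salicylaldehyde; the small electrophile should tolerate the two ortho substituents.

**Step 3**
Reactants: 3 3,5,6-tribromo-2-methoxybenzaldehyde
Product: 5 2,3,5-tribromo-6-methoxyphenol, via 2,3,5-tribromo-6-methoxyphenyl formate 4 (not isolated)
Conditions: mCPBA, CH2Cl2, 40 °C; then MeOH, Et3N (cat.), 20 °C
Reagents that add atoms: 3-chloroperoxybenzoic acid, OOC(=O)c1cccc(Cl)c1
Why: Baeyer–Villiger oxidation of an ortho-alkoxybenzaldehyde (Dakin-type); the ortho methoxy group supports aryl migration in the Criegee adduct, and the labile aryl formate is cleaved by methanolysis.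

**Step 4**
Reactants: 6 cyclohex-2-en-1-one
Product: 7 rac-(1R,6R)-7-oxabicyclo[4.1.0]heptan-2-one
Conditions: 30% aq. H2O2, NaOH (cat.), MeOH, 0 °C
Reagents that add atoms: hydrogen peroxide, OO
Why: Weitz–Scheffer nucleophilic epoxidation of an enone; the ring fusion is necessarily cis and the product is racemic.

**Step 5**
Reactants: 5 2,3,5-tribromo-6-methoxyphenol; 7 rac-(1R,6R)-7-oxabicyclo[4.1.0]heptan-2-one
Product: 9 2-(2,3,5-tribromo-6-methoxyphenoxy)cyclohex-2-en-1-one, via trans-3-hydroxy-2-aryloxycyclohexanone 8 (not isolated)
Conditions: KH (0.2 equiv), DMPU, THF, 65 °C; then p-TsOH·H2O (cat.), PhMe, 110 °C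
Reagents that add atoms: none
Why: The phenoxide opens the α,β-epoxy ketone by SN2 attack with inversion at the carbonyl-activated α-carbon, and the trans β-hydroxy ketone 8 then dehydrates (E1cB under base, completed by acid) to the 2-aryloxy enone; base is needed only in catalytic amount because the phenol reprotonates the alkoxide.

**Step 6**
Reactants: 9 2-(2,3,5-tribromo-6-methoxyphenoxy)cyclohex-2-en-1-one
Product: 12 2,4-dibromo-6-(2,3,5-tribromo-6-methoxyphenoxy)phenol, via 6,6-dibromo enone 10 (not isolated), via 2-bromo-6-aryloxyphenol 11 (not isolated)
Conditions: Br2 (3.05 equiv), HBr (cat.), AcOH, 20 → 70 °C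
Reagents that add atoms: bromine, BrBr
Why: Acid-catalysed enolization of 9 toward C6 gives the cross-conjugated dienol, which takes up two bromines at that carbon to give 10; loss of HBr across C5–C6 leaves a 6-bromocyclohexa-2,5-dienone whose C4 methylene tautomerizes at once, so that enone C1 becomes C1–OH and C6 becomes C2–Br of phenol 11. The third equivalent brominates 11 by electrophilic aromatic substitution at C4, the only free carbon ortho or para to the new hydroxyl, because the other ortho carbon is the ether carbon C6. The closest known reaction type is the bromination–dehydrobromination aromatization of cyclohexenones and cyclohexanones to bromophenols. No ring is closed and no stereocentre is formed; the existing carbocycle becomes ring A. The step needs site selectivity for C6 and C4 of the alicycle over the C2=C3 enol-ether bond and over ring B. The C2=C3 bond is the electron-poor alkene of an enone and carries a twisted, electron-poor aryloxy group, so addition of bromine there should be slow, and ring B has a single hydrogen, at C4', between two bromines on a ring that already bears three. The outcome should also not depend on whether the first bromine enters at C6 or at the γ-carbon C4, because either bromide loses HBr to the same phenol oxidation level and the hydroxyl then fixes the final positions.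

**Step 7**
Reactants: 12 2,4-dibromo-6-(2,3,5-tribromo-6-methoxyphenoxy)phenol
Product: 13 3,4,6-tribromo-2-(3,5-dibromo-2-hydroxyphenoxy)phenol
Conditions: BBr3 (3 equiv), CH2Cl2, −78 → 20 °C; then H2O
Reagents that add atoms: none
Why: Lewis-acid cleavage of an aryl methyl ether by bromide attack on the O-methyl carbon of the boron complex; diaryl ethers and aryl bromides are not cleaved under these conditions.

## Compound list

1 | 2-bromo-6-hydroxybenzaldehyde | O=Cc1c(O)cccc1Br | starting material
2 | 3,5,6-tribromo-2-hydroxybenzaldehyde | O=Cc1c(O)c(Br)cc(Br)c1Br | intermediate
3 | 3,5,6-tribromo-2-methoxybenzaldehyde | COc1c(C=O)c(Br)c(Br)cc1Br | intermediate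
4 | 2,3,5-tribromo-6-methoxyphenyl formate | COc1c(OC=O)c(Br)c(Br)cc1Br | intermediate (not isolated)
5 | 2,3,5-tribromo-6-methoxyphenol | COc1c(O)c(Br)c(Br)cc1Br | intermediate
6 | cyclohex-2-en-1-one | O=C1C=CCCC1 | starting material
7 | rac-(1R,6R)-7-oxabicyclo[4.1.0]heptan-2-one (cis-fused 2,3-epoxycyclohexanone, one enantiomer drawn) | O=C1CCC[C@H]2O[C@@H]12 | intermediate
8 | rac-(2S,3R)-3-hydroxy-2-(2,3,5-tribromo-6-methoxyphenoxy)cyclohexan-1-one (trans, one enantiomer drawn) | COc1c(O[C@H]2[C@H](O)CCCC2=O)c(Br)c(Br)cc1Br | intermediate (not isolated)
9 | 2-(2,3,5-tribromo-6-methoxyphenoxy)cyclohex-2-en-1-one | COc1c(OC2=CCCCC2=O)c(Br)c(Br)cc1Br | intermediate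
10 | 6,6-dibromo-2-(2,3,5-tribromo-6-methoxyphenoxy)cyclohex-2-en-1-one | COc1c(OC2=CCCC(Br)(Br)C2=O)c(Br)c(Br)cc1Br | intermediate (not isolated)
11 | 2-bromo-6-(2,3,5-tribromo-6-methoxyphenoxy)phenol | COc1c(Oc2cccc(Br)c2O)c(Br)c(Br)cc1Br | intermediate (not isolated)
12 | 2,4-dibromo-6-(2,3,5-tribromo-6-methoxyphenoxy)phenol (also named 3,4,6-tribromo-2-(3,5-dibromo-2-hydroxyphenoxy)anisole) | COc1c(Oc2cc(Br)cc(Br)c2O)c(Br)c(Br)cc1Br | intermediate
13 | 3,4,6-tribromo-2-(3,5-dibromo-2-hydroxyphenoxy)phenol | Oc1c(Br)cc(Br)cc1Oc1c(O)c(Br)cc(Br)c1Br | target

## Step count and least certain steps

Total step count: 7. Longest linear sequence: 6 steps (steps 1, 2, 3, 5, 6, 7); step 4 is a one-step side branch.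

**Step 6 (key step).**
- What may go wrong: bromine may add across the C2=C3 enol-ether bond in competition with enolization, which after loss of HBr and aromatization would leave a bromine at C5 of ring A. Dehydrobromination may also stall and leave alicyclic polybromides.
- Fallback: from 9, the aromatization and the bromination are separated and the oxidation is done without electrophilic bromine. Kinetic deprotonation at C6 with LiN(SiMe3)2 in THF at −78 °C and trapping with PhSeBr should give 6-(phenylselanyl)-2-(2,3,5-tribromo-6-methoxyphenoxy)cyclohex-2-en-1-one F1. Oxidation with H2O2 and syn-elimination of the selenoxide should give the cross-conjugated dienone, which tautomerizes to 2-(2,3,5-tribromo-6-methoxyphenoxy)phenol F2. Two equivalents of Br2 in AcOH at 20 °C then brominate F2 ortho and para to the hydroxyl. The route is rejoined at 12.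

**Step 5.**
- What may go wrong: the doubly ortho-substituted, weakly nucleophilic phenoxide may open the epoxide so slowly that base-induced rearrangement and self-condensation of the epoxy ketone take over, or dehydration may be incomplete.
- Fallback: from 5, the ether bond is made on a saturated ketone instead. Alkylation of 5 with 2-bromocyclohexanone (K2CO3, acetone, 56 °C), an SN2 reaction at an α-halo ketone, should give 2-(2,3,5-tribromo-6-methoxyphenoxy)cyclohexan-1-one F3. F3 is aromatized directly with four equivalents of Br2 in AcOH, the extra equivalent covering the additional oxidation level. The route is rejoined at 12.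

**Step 3.**
- What may go wrong: in the Criegee adduct the hydride may migrate in place of the electron-poor, doubly ortho-substituted aryl group, which would give the benzoic acid and not the formate.
- Fallback: from 3, the competing migrating group is changed from hydride to methyl. Addition of MeMgBr (THF, −78 °C) should give 1-(3,5,6-tribromo-2-methoxyphenyl)ethan-1-ol F4. Oxidation with Dess–Martin periodinane gives 1-(3,5,6-tribromo-2-methoxyphenyl)ethan-1-one F5. Baeyer–Villiger oxidation with CF3CO3H buffered by Na2HPO4, in which aryl migrates in preference to methyl, gives 2,3,5-tribromo-6-methoxyphenyl acetate F6. Methanolysis (K2CO3 (cat.), MeOH) then rejoins the route at 5.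

## Further compounds

F1 | step 6 | 6-(phenylselanyl)-2-(2,3,5-tribromo-6-methoxyphenoxy)cyclohex-2-en-1-one (racemic) | COc1c(OC2=CCCC([Se]c3ccccc3)C2=O)c(Br)c(Br)cc1Br
F2 | step 6 | 2-(2,3,5-tribromo-6-methoxyphenoxy)phenol | COc1c(Oc2ccccc2O)c(Br)c(Br)cc1Br
F3 | step 5 | 2-(2,3,5-tribromo-6-methoxyphenoxy)cyclohexan-1-one (racemic) | COc1c(OC2CCCCC2=O)c(Br)c(Br)cc1Br
F4 | step 3 | 1-(3,5,6-tribromo-2-methoxyphenyl)ethan-1-ol (racemic) | COc1c(C(C)O)c(Br)c(Br)cc1Br
F5 | step 3 | 1-(3,5,6-tribromo-2-methoxyphenyl)ethan-1-one | COc1c(C(C)=O)c(Br)c(Br)cc1Br
F6 | step 3 | 2,3,5-tribromo-6-methoxyphenyl acetate | COc1c(OC(C)=O)c(Br)c(Br)cc1Br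
A1 | alternative 1 | methyl 6-(2-methoxyphenoxy)-5-oxohexanoate | COc1ccccc1OCC(=O)CCCC(=O)OC
A2 | alternative 1 | 2-(2-methoxyphenoxy)cyclohexane-1,3-dione | COc1ccccc1OC1C(=O)CCCC1=O
A3 | alternative 1 | 3-bromo-2-(2-methoxyphenoxy)cyclohex-2-en-1-one | COc1ccccc1OC1=C(Br)CCCC1=O
A4 | alternative 2 | 2-iodo-3-(4,4,5,5-tetramethyl-1,3,2-dioxaborolan-2-yl)phenyl trifluoromethanesulfonate | CC1(C)OB(OC1(C)C)c1cccc(OS(=O)(=O)C(F)(F)F)c1I
A5 | alternative 2 | 2-methoxyphenol | COc1ccccc1O
A6 | alternative 2 | 2-[3-bromo-2-(2-methoxyphenoxy)phenyl]-4,4,5,5-tetramethyl-1,3,2-dioxaborolane | COc1ccccc1Oc1c(Br)cccc1B1OC(C)(C)C(C)(C)O1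
A7 | alternative 3 | 3-bromo-2-(2-formylphenoxy)benzaldehyde | O=Cc1ccccc1Oc1c(Br)cccc1C=O
A8 | alternative 3 | 3-bromo-2-(2-hydroxyphenoxy)phenol | Oc1ccccc1Oc1c(O)cccc1Br
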